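A direct plan would acylate the ring A phenol (15 below) with a bromoacetyl unit and extend it by Wittig olefination and diazo transfer to the diazo ketone A1.
Ring B would then be built on A1 by a photochemical Wolff/Danheiser benzannulation with the siloxyalkyne A2, and desilylation would give the didepside A3.
A3 would be esterified (carbodiimide, DMAP) with the dibenzyl-protected ring C acid A4 and debenzylated.
Weak point 1, the run-up to the benzannulation: five linear steps would carry a base-labile aryl ester through enolisation and diazo transfer, and three more would make the volatile alkyne A2, only to reach the precursor of one simple resorcylate ring.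
Weak point 2, the benzannulation itself: irradiation of an ester-substituted diazo enone beside an aryl ester, followed by closure of an electron-poor triene, would put the least certain step at the end of the longest sequence.
Weak point 3, the late esterification of the doubly ortho-substituted acid A4 with the phenol of A3: it would be slow, would compete with N-acylurea formation and with the second phenol, and would cost benzylation, hot saponification and hydrogenolysis that build nothing.

**Retrosynthetic overview**
- Each ring of the target is an orsellinoyl unit (a cyclised tetraketide), and both links are aryl esters of doubly ortho-substituted acids: O4–C7' between rings A and B, O4'–C7'' between rings B and C. Both esters are made from ketenes, never from an acid.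
- Key disconnection: ring C (C1''–C6'') and the ester O4'–C7'' are cut together, back to the open-chain diketo-dioxinone 7 and the one free phenol of ring B acetonide 8; ring C closes by aldol condensation (bond C1''–C6'').
- Ring B is made first, from the same 7 (bond C1'–C6'), and is born as benzodioxinone 8, which hides O2' and C7' and is the latent acyl donor for the last bond.
- Last bond O4–C7': light opens the benzodioxinone of 11 to a quinone ketene, which the ring A phenol 15 captures. Ring order: B, then C, then union with ring A.
- By design there is no diazo compound, no activation of a hindered acid and no protecting group on rings B and C; precursor 7 costs two steps and serves twice.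

Key step: step 4

Remark on the chemistry: the target has no stereocentre. Ring A is the methyl ester ring (unprimed atoms), ring B the middle ring (primed), ring C the terminal dihydroxy ring (double-primed); C7' and C7'' are the ester carbonyl carbons of rings B and C. Compounds 1, 2, 5 and 12 are taken as commercial.

Step 1
Reactants: 1 2,2,6-trimethyl-4H-1,3-dioxin-4-one; 2 acetyl chloride
Product: 4 2,2-dimethyl-6-(2-oxopropyl)-4H-1,3-dioxin-4-one, via lithium dienolate 3 (not isolated)
Conditions: 1 (2.0 equiv), LiN(SiMe3)2 (2.0 equiv), THF, −78 °C; then 2 (1.0 equiv), −78 °C; 1 M HCl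
Reagents that add atoms: none
Why: Vinylogous deprotonation of the dioxinone and C-acylation of the dienolate at its exocyclic gamma carbon by the acid chloride (crossed Claisen-type acylation), the second equivalent of dienolate absorbing the more acidic product.

Step 2
Reactants: 4 2,2-dimethyl-6-(2-oxopropyl)-4H-1,3-dioxin-4-one; 5 N-methoxy-N-methylacetamide
Product: 7 6-(2,4-dioxopentyl)-2,2-dimethyl-4H-1,3-dioxin-4-one, via dilithium dianion 6 (not isolated)
Conditions: LiN(i-Pr)2 (2.2 equiv), THF, −78 °C; then 5 (1.0 equiv), −78 to −20 °C; aq. NH4Cl (pH 5); crude 7 used directly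
Reagents that add atoms: none
Why: Claisen condensation of a 1,3-dicarbonyl dianion, which reacts at its more basic terminal carbon, with an N-methoxy-N-methylamide (Weinreb ketone synthesis), whose chelated tetrahedral adduct should hold until work-up and so prevent over-reaction.

Step 3
Reactants: 7 6-(2,4-dioxopentyl)-2,2-dimethyl-4H-1,3-dioxin-4-one
Product: 8 7-hydroxy-2,2,5-trimethyl-4H-1,3-benzodioxin-4-one
Conditions: Et3N (2 equiv), CH2Cl2, 25 °C; then 1 M HCl wash
Reagents that add atoms: none
Why: Amine-induced intramolecular vinylogous aldol condensation of dioxinone C-5 onto the terminal methyl ketone (bond C1'–C6'), followed by loss of water and enolisation, the known late aromatisation of diketo-dioxinones that gives ring B as its acetonide with only O-7 (the future O4') free.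

Step 4
Reactants: 8 7-hydroxy-2,2,5-trimethyl-4H-1,3-benzodioxin-4-one; 7 6-(2,4-dioxopentyl)-2,2-dimethyl-4H-1,3-dioxin-4-one
Product: 11 2,2,5-trimethyl-4-oxo-4H-1,3-benzodioxin-7-yl 2,4-dihydroxy-6-methylbenzoate, via acylketene 9 (not isolated), via aryl triketo ester 10 (not isolated)
Conditions: 8 (2.0 equiv), 7 (1.0 equiv), toluene (0.05 M), 110 °C, N2 sweep; then Et3N (1.0 equiv), CH2Cl2, 0 to 25 °C; 1 M HCl
Reagents that add atoms: none
Why: Heating 7 causes a retro-hetero-Diels–Alder loss of acetone to acylketene 9, which the only free phenol of 8 captures through the usual six-membered, proton-relayed addition to give aryl 3,5,7-trioxooctanoate 10, so that the ester bond O4'–C7'' is made from a ketene and not from a hindered acid. Amine then induces the intramolecular aldol condensation of the C2 methylene of 10 onto the C7 methyl ketone (6-(enolexo)-exo-trig, forming C1''–C6''), and loss of water with enolisation of the two remaining ketones gives aromatic ring C with its 2''- and 4''-hydroxyls free. The closest known reaction is the resorcylate synthesis in which diketo-dioxinones are thermolysed with an alcohol and the triketo ester is aromatised late, together with the long-known capture of dioxinone-derived acylketenes by phenols to give aryl beta-keto esters. No stereocentre is formed, and any 7 that aromatises without fragmenting merely becomes more 8. The step needs capture of the ketene by 8 ahead of its internal cyclisation to a pyranone, which the excess of 8 should secure, and aldol closure of 10 ahead of lactonisation or Claisen closure with loss of the aryloxide, which the intrinsically fast C2-to-C7 aldol of 3,5,7-triketo esters under a weak, non-nucleophilic base at low temperature should secure. Over-acylation should be largely avoided because the phenols of ring C appear only after the ketene has been consumed.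

Step 5
Reactants: 12 methyl orsellinate (methyl 2,4-dihydroxy-6-methylbenzoate)
Product: 14 methyl 4-(benzyloxy)-2-methoxy-6-methylbenzoate, via methyl 4-(benzyloxy)-2-hydroxy-6-methylbenzoate 13 (not isolated)
Conditions: BnBr (1.05 equiv), K2CO3 (1.2 equiv), DMF, 25 °C; then MeI (3 equiv), K2CO3 (2 equiv), 50 °C
Reagents that add atoms: benzyl bromide, BrCc1ccccc1; iodomethane, CI
Why: Two Williamson etherifications in one pot: one equivalent of benzyl bromide should alkylate only the free, more acidic 4-OH while the 2-OH is held by its hydrogen bond to the ester, and excess iodomethane at 50 °C then methylates the chelated phenol.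

Step 6
Reactants: 14 methyl 4-(benzyloxy)-2-methoxy-6-methylbenzoate
Product: 15 methyl 4-hydroxy-2-methoxy-6-methylbenzoate
Conditions: H2 (1 atm), 10% Pd/C, EtOAc, 25 °C
Reagents that add atoms: none
Why: Catalytic hydrogenolysis of the benzyl aryl ether, to which the methyl ester and the methyl ether are inert.

Step 7
Reactants: 11 2,2,5-trimethyl-4-oxo-4H-1,3-benzodioxin-7-yl 2,4-dihydroxy-6-methylbenzoate; 15 methyl 4-hydroxy-2-methoxy-6-methylbenzoate
Product: 17 methyl 4-({4-[(2,4-dihydroxy-6-methylbenzoyl)oxy]-2-hydroxy-6-methylbenzoyl}oxy)-2-methoxy-6-methylbenzoate (target), via quinone ketene 16 (not isolated)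
Conditions: 15 (4 equiv), hν (300 nm), dry degassed CH2Cl2 (0.01 M in 11), 25 °C
Reagents that add atoms: none
Why: Photochemical acylation, in which excitation of the 2,2-dimethylbenzodioxinone expels acetone by cycloreversion to the o-quinone ketene 16 and phenol 15 adds to it to form the aryl salicylate bond O4–C7' and free the 2'-OH under neutral conditions; the excess of 15 should outcompete the 4''-OH of ring C, and the hydrogen-bonded salicylate esters of substrate and product should dissipate excitation by proton transfer and so resist photo-Fries rearrangement.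

**Compound list**
1 | 2,2,6-trimethyl-4H-1,3-dioxin-4-one | CC1=CC(=O)OC(C)(C)O1 | starting material
2 | acetyl chloride | CC(Cl)=O | starting material
3 | lithium 2,2-dimethyl-6-methylidene-6H-1,3-dioxin-4-olate | [Li+].[O-]C1=CC(=C)OC(C)(C)O1 | intermediate
4 | 2,2-dimethyl-6-(2-oxopropyl)-4H-1,3-dioxin-4-one | CC(=O)CC1=CC(=O)OC(C)(C)O1 | intermediate
5 | N-methoxy-N-methylacetamide | CC(=O)N(C)OC | starting material
6 | dilithium 2,2-dimethyl-6-(2-oxidoprop-2-en-1-ylidene)-6H-1,3-dioxin-4-olate | [Li+].[Li+].C=C([O-])C=C1C=C([O-])OC(C)(C)O1 | intermediate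
7 | 6-(2,4-dioxopentyl)-2,2-dimethyl-4H-1,3-dioxin-4-one | CC(=O)CC(=O)CC1=CC(=O)OC(C)(C)O1 | intermediate
8 | 7-hydroxy-2,2,5-trimethyl-4H-1,3-benzodioxin-4-one | Cc1cc(O)cc2OC(C)(C)OC(=O)c12 | intermediate
9 | 3,5,7-trioxooct-1-en-1-one | CC(=O)CC(=O)CC(=O)C=C=O | intermediate
10 | 2,2,5-trimethyl-4-oxo-4H-1,3-benzodioxin-7-yl 3,5,7-trioxooctanoate | CC(=O)CC(=O)CC(=O)CC(=O)Oc1cc(C)c2C(=O)OC(C)(C)Oc2c1 | intermediate
11 | 2,2,5-trimethyl-4-oxo-4H-1,3-benzodioxin-7-yl 2,4-dihydroxy-6-methylbenzoate | Cc1cc(O)cc(O)c1C(=O)Oc1cc(C)c2C(=O)OC(C)(C)Oc2c1 | intermediate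
12 | methyl orsellinate (methyl 2,4-dihydroxy-6-methylbenzoate) | COC(=O)c1c(C)cc(O)cc1O | starting material
13 | methyl 4-(benzyloxy)-2-hydroxy-6-methylbenzoate | COC(=O)c1c(C)cc(OCc2ccccc2)cc1O | intermediate
14 | methyl 4-(benzyloxy)-2-methoxy-6-methylbenzoate | COC(=O)c1c(C)cc(OCc2ccccc2)cc1OC | intermediate
15 | methyl 4-hydroxy-2-methoxy-6-methylbenzoate | COC(=O)c1c(C)cc(O)cc1OC | intermediate
16 | 5-methyl-3-oxo-4-(oxomethylidene)cyclohexa-1,5-dien-1-yl 2,4-dihydroxy-6-methylbenzoate | O=C=C1C(=O)C=C(OC(=O)c2c(C)cc(O)cc2O)C=C1C | intermediate
17 | methyl 4-({4-[(2,4-dihydroxy-6-methylbenzoyl)oxy]-2-hydroxy-6-methylbenzoyl}oxy)-2-methoxy-6-methylbenzoate | COC(=O)c1c(C)cc(OC(=O)c2c(C)cc(OC(=O)c3c(C)cc(O)cc3O)cc2O)cc1OC | target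

Total step count: 7. Longest linear sequence: 5 steps (steps 1, 2, 3, 4 and 7).

**Steps most likely to fail**

Step 4. The acylketene may cyclise onto its own enol to a pyranone faster than the electron-poor phenol of 8 adds. The aryl triketo ester may also lactonise or close in the Claisen sense with expulsion of the aryloxide instead of undergoing the aldol closure. The fallback brings ring C in as a finished arene and sets out from 8 and 12. Exhaustive benzylation of 12 (BnBr, K2CO3, DMF, 70 °C) would give methyl 2,4-bis(benzyloxy)-6-methylbenzoate F1. Saponification (KOH, DMSO–H2O, 90 °C) would give 2,4-bis(benzyloxy)-6-methylbenzoic acid F2, the same compound as A4. F2 would be joined to the phenol of 8 through its mixed trifluoroacetic anhydride ((CF3CO)2O, toluene, 25 °C) to give 2,2,5-trimethyl-4-oxo-4H-1,3-benzodioxin-7-yl 2,4-bis(benzyloxy)-6-methylbenzoate F3. Hydrogenolysis (H2, 10% Pd/C, EtOAc) comes back to the route at 11.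

Step 7. The quinone ketene may be captured by the free 4''-OH of a second molecule of 11 (oligomer formation) instead of by 15, or the depside ester may suffer a light-induced acyl shift. The fallback reverses the order of the two ester bonds and uses no light; it sets out from 15 and 7. Thermolysis of 7 with 15 (toluene, 110 °C; then Et3N, CH2Cl2), as in step 4, would build ring B directly on the ring A phenol. This would give methyl 4-[(2,4-dihydroxy-6-methylbenzoyl)oxy]-2-methoxy-6-methylbenzoate F4, the same compound as A3. A second thermolysis of 7 with F4, whose 2'-OH is chelated and whose 4'-OH is free, would build ring C and come back to the route at 17.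

Step 2. The dianion may take a proton from the amide, acylation may occur on oxygen, or the 1,3-diketone of 7 may cyclise during isolation. The fallback carries the terminal ketone in masked form and sets out from 1. Commercial ethyl (2-methyl-1,3-dioxolan-2-yl)acetate (CCOC(=O)CC1(C)OCCO1) would be converted (MeNHOMe·HCl, i-PrMgCl, THF, −20 °C) into N-methoxy-N-methyl-2-(2-methyl-1,3-dioxolan-2-yl)acetamide F5. Lithium dienolate 3 (from 1 and LiN(SiMe3)2, THF, −78 °C) would be acylated by F5 to give 2,2-dimethyl-6-[3-(2-methyl-1,3-dioxolan-2-yl)-2-oxopropyl]-4H-1,3-dioxin-4-one F6. Mild hydrolysis of the ketal (aq. HCl, THF, 0 °C) comes back to the route at 7, so the 1,3-diketone is unmasked only at the last moment.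

**Further compounds**
F1 | step 4 | methyl 2,4-bis(benzyloxy)-6-methylbenzoate | COC(=O)c1c(C)cc(OCc2ccccc2)cc1OCc1ccccc1
F2 | step 4 | 2,4-bis(benzyloxy)-6-methylbenzoic acid | OC(=O)c1c(C)cc(OCc2ccccc2)cc1OCc1ccccc1
F3 | step 4 | 2,2,5-trimethyl-4-oxo-4H-1,3-benzodioxin-7-yl 2,4-bis(benzyloxy)-6-methylbenzoate | Cc1cc(OCc2ccccc2)cc(OCc2ccccc2)c1C(=O)Oc1cc(C)c2C(=O)OC(C)(C)Oc2c1
F4 | step 7 | methyl 4-[(2,4-dihydroxy-6-methylbenzoyl)oxy]-2-methoxy-6-methylbenzoate | COC(=O)c1c(C)cc(OC(=O)c2c(C)cc(O)cc2O)cc1OC
F5 | step 2 | N-methoxy-N-methyl-2-(2-methyl-1,3-dioxolan-2-yl)acetamide | CON(C)C(=O)CC1(C)OCCO1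
F6 | step 2 | 2,2-dimethyl-6-[3-(2-methyl-1,3-dioxolan-2-yl)-2-oxopropyl]-4H-1,3-dioxin-4-one | CC1(CC(=O)CC2=CC(=O)OC(C)(C)O2)OCCO1
A1 | direct plan | 3-methoxy-4-(methoxycarbonyl)-5-methylphenyl (2E)-5-diazo-3-methyl-4-oxopent-2-enoate | COC(=O)c1c(C)cc(OC(=O)/C=C(\C)C(=O)C=[N+]=[N-])cc1OC
A2 | direct plan | (triisopropylsilyloxy)ethyne | C#CO[Si](C(C)C)(C(C)C)C(C)C
A3 | direct plan | methyl 4-[(2,4-dihydroxy-6-methylbenzoyl)oxy]-2-methoxy-6-methylbenzoate | COC(=O)c1c(C)cc(OC(=O)c2c(C)cc(O)cc2O)cc1OC
A4 | direct plan | 2,4-bis(benzyloxy)-6-methylbenzoic acid | OC(=O)c1c(C)cc(OCc2ccccc2)cc1OCc1ccccc1
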